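## The problem

The target, (1R,2S)-1-(3,4-dimethoxyphenyl)-6,7-dimethoxy-2,3-dimethyl-1,2-dihydronaphthalene (9), is a 1-aryl-1,2-dihydronaphthalene. Ring A is a dimethoxybenzo ring fused through C4a and C8a to the carbocyclic ring B. Ring B carries the pendant 3,4-dimethoxyphenyl ring C on C1, methyl groups on C2 and C3, and a trisubstituted C3=C4 double bond conjugated with ring A. There are only two stereocentres, the diarylmethine C1 (R) and the methyl-bearing C2 (S), and they are trans. C1 is doubly benzylic and is best made by capture of a planar benzylic cation, so the methyl group next to it can decide the face; C2 can control C1, not the reverse. Absolute configuration is a separate question, because every simple precursor that has both methyl groups on ring B is flat or mirror-symmetric. The compound sits at the dihydronaphthalene oxidation level: an intermediate with the C3=C4 bond and a leaving group, radical or metal on C1 is one proton or hydrogen atom away from a naphthalene. Acid can also move the double bond to the tetrasubstituted C1=C2 position, which would erase both stereocentres, and the electron-rich rings make every benzylic C–O bond easy to ionise. The enabling feature is symmetry: ring A is symmetric about the C6/C7 methoxy pair, its adjacent carbons C8a and C4a bear C1 and C4, and C2 and C3 each bear a methyl group, so a symmetric aryne and a symmetric furan can make both bonds between ring A and ring B at once.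

## Retrosynthesis

Ring B positions are numbered as in the target throughout (C1 aryl, C2 and C3 methyl, C4 alkene CH).

**9 from 8.** The last bond made is the C3=C4 π bond. Adding acetic acid across it in the retro sense puts an acetoxy group on C4 and a hydrogen on C3 and gives tetralin acetate 8. The neighbouring choice, to keep the styrene and make the C1–aryl bond last, is rejected on mechanistic grounds. A cation, radical or metal on C1 of a compound that already has the C3=C4 bond is the σ-complex of a fully aromatic ring and will lose the C2 hydrogen before it can be arylated. Precursor 8 is no simpler in skeleton, but it cannot aromatise and its oxygen function is a handle for resolution. The forward elimination has only one direction to go (C3–H is the only β-hydrogen) and must leave C1 and C2 alone.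

**8 from 7.** Cutting the acyl–oxygen bond leads to racemic alcohol 7; this is where the enantiomers are separated. Alcohol 7 is the first chiral compound of the route, because the step that makes it breaks one of two enantiotopic C–O bonds in an achiral medium. A catalytic desymmetrisation would be more economical, but two obvious versions are not dependable here:
- Enantioselective acid-catalysed arylation of a bridging benzylic ether has no precedent to rest a plan on.
- Hydride-induced SN2′ opening of the unsaturated adduct 4 is well known only for disubstituted alkenes; here it would have to add to a tetrasubstituted alkene and would give exactly the aromatisation-prone alcohol excluded above.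

Lipase-catalysed acylation of a secondary benzylic carbinol is therefore chosen. Its price is half of the material. The forward step must discriminate the enantiomers of a hindered carbinol.

**7 from 5 and 6.** The bond between C1 and ring C is cut and C1 is reconnected to the oxygen on C4, giving the meso 1,4-epoxytetralin 5 and 1,2-dimethoxybenzene 6. This Friedel–Crafts cut is preferred to a cross-coupling for three reasons:
- It uses the ether oxygen already present as the leaving group.
- It needs no prefunctionalised arene; substitution of 6 para to a methoxy group gives the 3,4-dimethoxyphenyl pattern.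
- It places the aryl group by substrate control. Both methyl groups lie on the face opposite the bridge, so one of them is always pseudo-axial on that face of the benzylic cation, and the arene enters from the face the oxygen leaves, trans to the C2 methyl.

The precursor is meso and ring C is a commodity. The forward reaction must stop after one arylation and leave the liberated alcohol intact.

**5 from 4.** Ether 5 comes from the unsaturated adduct 4 by retro-hydrogenation of the C2–C3 bond. Saturation before ionisation is essential: from 4 the cation would be allylic, arylation could occur at C1 or C3, and the product could again lose water to an aromatic ring. Hydrogenation also fixes the two methyl groups cis, which is what makes the arylation face-selective. The forward step needs syn addition of hydrogen to a strained tetrasubstituted alkene without hydrogenolysis of the benzylic C–O bonds.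

**4 from 1 and 2 via 3.** Adduct 4 is cut at C1–C8a and C4–C4a in a retro-[4+2] sense, giving 4,5-dimethoxybenzyne 3 (from silyl triflate 1) and 3,4-dimethylfuran 2. Cutting both bonds at once is better than cutting one (a Friedel–Crafts ring closure of a chain that already carries the stereocentres) or building ring A last. Aryne and diene are each symmetric, so there is no regiochemistry to control, and C1–C4 arrive with both methyl groups and a latent leaving group on C1 and on C4. Both precursors are purchasable. The forward step only has to generate 3 under conditions mild enough for the acid-sensitive adduct.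

## Roads not taken

**Alternative 1:** photoenol Diels–Alder with a chiral crotonimide.
- Cut: C1–C2 and C3–C4 of ring B.
- Forward key step: irradiation near 350 nm converts 2-(3,4-dimethoxybenzyl)-4,5-dimethoxybenzaldehyde A1 into its hydroxy-o-quinodimethane, which is trapped by 4-benzyl-3-[(E)-but-2-enoyl]oxazolidin-2-one A2 (one enantiomer, chosen for the drawn ring B configuration) to give the 1-aryl-4-hydroxy-2-methyltetralin-3-carbonyl oxazolidinone A3.
- Merits: ring B and the trans C1/C2 pair form in one step, and the auxiliary sets absolute configuration without resolution. In that respect it is better than the chosen plan.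
- Weak points: a β-methyl-substituted imide is a slow dienophile and must compete with reketonisation of the photoenol. The geometry of the aryl-bearing dienol terminus decides C1. Facial control by an uncomplexed auxiliary in a photochemical cycloaddition is uncertain. After the key step the C3 acyl group must be reduced to a methyl group and the C4 hydroxyl eliminated without moving the alkene, which adds several steps on top of the preparation of A1.
- Comparison: the chosen plan sets against its lost half of material a shorter sequence of ground-state reactions from purchased compounds and no carbonyl-to-methyl adjustment.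

**Alternative 2:** oxazoline-directed dearomatising arylation and methylation.
- Cut: the C1–aryl and C2–methyl bonds on an intact naphthalene.
- Forward key step: 3,4-dimethoxyphenyllithium A5 adds to C1 of (R)-4-tert-butyl-2-(6,7-dimethoxy-3-methylnaphthalen-2-yl)-4,5-dihydrooxazole A4, and the aza-enolate is methylated at C2 with iodomethane A6 to give the trans-1-aryl-2-methyl-2-oxazolinyl-1,2-dihydronaphthalene A7.
- Merits: both stereocentres and the absolute configuration are set in one step of a reliably trans-selective reaction type, and A7 already has the C3=C4 bond with no leaving group that could aromatise. This is clearly better stereocontrol than a resolution.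
- Weak points: the oxazoline carbon is not part of the target and sits on a quaternary C2; it must be excised with replacement by hydrogen with retention (hydrolysis to the aldehyde, then decarbonylation). The C3 methyl ortho to the oxazoline invites lateral lithiation by A5, the electron-rich naphthalene is a poorer acceptor, and A4 needs its own multi-step naphthalene synthesis.
- Comparison: the chosen plan has no auxiliary carbon to remove and far shorter access to its substrates.

**Alternative 3:** cobalt [2+2+2] assembly of rings A and B.
- Cut: C4a–C8a, C5–C6 and C7–C8, so ring A is made last and ring B closes in the same event.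
- Forward key step: CpCo(CO)2 A11 under light and heat couples the (Z)-3-(3,4-dimethoxyphenyl)-4,5-dimethyloct-5-ene-1,7-diyne A8 with bis(pinacolatoboryl)ethyne A9 to give the 6,7-bis(pinacolatoboryl) analogue A10; oxidation of both C–B bonds and double O-methylation would follow.
- Merits: convergent, and the diboryl intermediate would be better than the chosen plan for varying the C6/C7 substituents.
- Weak points: it builds a ring that can be bought with its methoxy groups in place. Both stereocentres must already exist in acyclic A8, whose C1–H is propargylic and benzylic and therefore prone to epimerisation, so the stereochemical problem is postponed, not solved. The Z-enediyne needs its own synthesis.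
- Comparison: the chosen plan starts from ring A intact and deals with the stereocentres on a rigid bicyclic frame.

Key step: step 1

Assumption: 1, 2 and 6 are taken as purchased compounds, and a racemic compound is written in SMILES as its two enantiomers joined by a dot.

## Route

Step 1
Reactants: 1 4,5-dimethoxy-2-(trimethylsilyl)phenyl trifluoromethanesulfonate; 2 3,4-dimethylfuran
Product: 4 meso-(1R,4S)-6,7-dimethoxy-2,3-dimethyl-1,4-dihydro-1,4-epoxynaphthalene, via 4,5-dimethoxybenzyne 3 (not isolated)
Conditions: CsF (3 equiv), 2 (3 equiv), MeCN, 25 °C
Reagents that add atoms: none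
Why: Fluoride attacks silicon of 1 and the aryl anion expels the ortho triflate, releasing aryne 3 at room temperature without strong base. The strained triple bond of 3 adds across C2 and C5 of furan 2 in a concerted suprafacial [4+2] cycloaddition; the closest known reaction type is the Diels–Alder trapping of fluoride-generated arynes by furans. Ring B closes as a six-membered carbocycle by intermolecular cycloaddition, C1–C8a and C4–C4a forming together, with the furan oxygen left as a 1,4-bridge. The two new stereocentres are the bridgeheads; the bridge forces them cis and the mirror plane through the oxygen makes 4 meso. No regio- or facial selectivity is needed because 3 and 2 are both symmetric; the only requirement is that the furan outcompetes other aryne traps, which the excess of 2 should secure. Adduct 4 is acid-labile (ring opening to a naphthol), so it should be purified on base-washed silica.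

Step 2
Reactants: 4 meso-(1R,4S)-6,7-dimethoxy-2,3-dimethyl-1,4-dihydro-1,4-epoxynaphthalene
Product: 5 meso-(1R,2S,3R,4S)-6,7-dimethoxy-2,3-dimethyl-1,2,3,4-tetrahydro-1,4-epoxynaphthalene (both methyl groups endo, anti to the oxygen bridge)
Conditions: H2 (3 atm), 10% Pd/C, K2CO3 (cat.), EtOAc, 25 °C
Reagents that add atoms: none
Why: Heterogeneous catalytic hydrogenation; the strained alkene should take up H2 syn from the exo face (the side of the oxygen bridge, away from ring A), so both methyl groups end up endo and cis and the product stays meso. Low pressure, an aprotic solvent and a trace of base are chosen to spare the benzylic C–O bonds from hydrogenolysis and acid opening.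

Step 3
Reactants: 5 meso-(1R,2S,3R,4S)-6,7-dimethoxy-2,3-dimethyl-1,2,3,4-tetrahydro-1,4-epoxynaphthalene; 6 1,2-dimethoxybenzene
Product: 7 rac-(1R,2S,3S,4R)-4-(3,4-dimethoxyphenyl)-6,7-dimethoxy-2,3-dimethyl-1,2,3,4-tetrahydronaphthalen-1-ol (racemate; hydroxyl and aryl cis to each other and trans to both methyl groups)
Conditions: BF3·OEt2 (0.2 equiv), 6 (5 equiv), CH2Cl2, −78 to −40 °C; Et3N quench
Reagents that add atoms: none
Why: Lewis acid ionisation of the strained benzylic ether gives a 4-methoxybenzyl-type cation that alkylates 6 para to a methoxy group (Friedel–Crafts alkylation). Because the methyl groups are cis, one is always pseudo-axial on the face opposite the departing oxygen, so 6 should add from the oxygen face: aryl trans to the adjacent methyl and cis to the hydroxyl. Either enantiotopic C–O bond can break, so 7 is racemic, and ring B is at the tetralin level, so aromatisation is not possible.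

Step 4
Reactants: 7 rac-(1R,2S,3S,4R)-4-(3,4-dimethoxyphenyl)-6,7-dimethoxy-2,3-dimethyl-1,2,3,4-tetrahydronaphthalen-1-ol
Product: 8 (1R,2S,3S,4R)-4-(3,4-dimethoxyphenyl)-6,7-dimethoxy-2,3-dimethyl-1,2,3,4-tetrahydronaphthalen-1-yl acetate
Conditions: immobilised Candida antarctica lipase B, vinyl acetate (3 equiv), t-BuOMe, 35 °C, to about half conversion
Reagents that add atoms: vinyl acetate, CC(=O)OC=C
Why: Lipase-catalysed enantioselective transesterification (kinetic resolution) of a secondary benzylic alcohol; by the empirical size rule for lipases (aryl side large, CHMe side medium) the (1R) carbinol should be acetylated faster. Acetate 8 is separated from the unreacted enantiomer of 7 by chromatography, and its configuration is to be confirmed before it is carried on.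

Step 5
Reactants: 8 (1R,2S,3S,4R)-4-(3,4-dimethoxyphenyl)-6,7-dimethoxy-2,3-dimethyl-1,2,3,4-tetrahydronaphthalen-1-yl acetate
Product: 9 (1R,2S)-1-(3,4-dimethoxyphenyl)-6,7-dimethoxy-2,3-dimethyl-1,2-dihydronaphthalene
Conditions: p-TsOH·H2O (5 mol%), toluene, 60 °C
Reagents that add atoms: none
Why: Acid-catalysed E1 elimination of a benzylic acetate; ionisation is assisted by the para methoxy group and the only β-hydrogen is on the adjacent methyl-bearing carbon, so the double bond can only form as the styrenic C3=C4 bond of 9. The aryl- and methyl-bearing centres take no part and should keep their trans (1R,2S) configuration.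

## Compound list

1 | 4,5-dimethoxy-2-(trimethylsilyl)phenyl trifluoromethanesulfonate | COc1cc(OS(=O)(=O)C(F)(F)F)c([Si](C)(C)C)cc1OC | starting material
2 | 3,4-dimethylfuran | Cc1cocc1C | starting material
3 | 4,5-dimethoxybenzyne | COC1=CC#CC=C1OC | intermediate
4 | meso-(1R,4S)-6,7-dimethoxy-2,3-dimethyl-1,4-dihydro-1,4-epoxynaphthalene | COc1cc2c(cc1OC)[C@H]1O[C@@H]2C(C)=C1C | intermediate
5 | meso-(1R,2S,3R,4S)-6,7-dimethoxy-2,3-dimethyl-1,2,3,4-tetrahydro-1,4-epoxynaphthalene | COc1cc2c(cc1OC)[C@H]1O[C@@H]2[C@@H](C)[C@H]1C | intermediate
6 | 1,2-dimethoxybenzene | COc1ccccc1OC | starting material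
7 | rac-(1R,2S,3S,4R)-4-(3,4-dimethoxyphenyl)-6,7-dimethoxy-2,3-dimethyl-1,2,3,4-tetrahydronaphthalen-1-ol (racemate) | COc1ccc([C@@H]2c3cc(OC)c(OC)cc3[C@H](O)[C@@H](C)[C@H]2C)cc1OC.COc1ccc([C@H]2c3cc(OC)c(OC)cc3[C@@H](O)[C@H](C)[C@@H]2C)cc1OC | intermediate
8 | (1R,2S,3S,4R)-4-(3,4-dimethoxyphenyl)-6,7-dimethoxy-2,3-dimethyl-1,2,3,4-tetrahydronaphthalen-1-yl acetate | COc1ccc([C@@H]2c3cc(OC)c(OC)cc3[C@H](OC(C)=O)[C@@H](C)[C@H]2C)cc1OC | intermediate
9 | (1R,2S)-1-(3,4-dimethoxyphenyl)-6,7-dimethoxy-2,3-dimethyl-1,2-dihydronaphthalene | COc1ccc([C@@H]2c3cc(OC)c(OC)cc3C=C(C)[C@H]2C)cc1OC | target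

Total step count: 5. Longest linear sequence: 5 steps (from 1 or 2 to 9).

## Least certain steps

**Step 1 (key step).** The aryne may be lost to side reactions (addition of fluoride or adventitious nucleophiles, self-condensation) because the volatile diene cannot be kept at high concentration, and the adduct may open under acid during isolation. Fallback: the same aryne is generated by halogen–lithium exchange instead of desilylation. 1,2-Dibromo-4,5-dimethoxybenzene F1 is treated with n-BuLi in toluene at −78 °C in the presence of 2; the resulting (2-bromo-4,5-dimethoxyphenyl)lithium F2 loses LiBr on warming, and 3 is trapped as before. This sets out from 2 and comes back to the route at 4.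

**Step 3.** The product may re-ionise at its new benzylic C–O bond under the same Lewis acid, leading to a second arylation or to premature elimination that cannot be resolved. Reversible proton loss from the cation could also scramble the methyl-bearing centre next to it. Fallback: C–O cleavage and arylation are separated, so the remaining oxygen is masked as an ester before any cation meets the arene. Ether 5 is opened with acetyl bromide (ZnBr2 cat., CH2Cl2, 0 °C) to racemic 4-bromo-6,7-dimethoxy-2,3-dimethyl-1,2,3,4-tetrahydronaphthalen-1-yl acetate F3. The benzylic bromide alone is then ionised with AgOTf in the presence of 6 (CH2Cl2, −40 °C), a halophile that should leave the acetate alone, to give racemic 4-(3,4-dimethoxyphenyl)-6,7-dimethoxy-2,3-dimethyl-1,2,3,4-tetrahydronaphthalen-1-yl acetate F4 with the same anti-to-methyl selectivity. Methanolysis (K2CO3, MeOH) returns the alcohol. This sets out from 5 and comes back at 7.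

**Step 4.** Acylation may be slow or poorly selective, because the carbinol is flanked by a branched carbon and a peri-substituted ring, and the sense of selectivity may be opposite to the rule. In that case the unreacted alcohol is the useful enantiomer and would be dehydrated directly. Fallback: classical resolution through covalent diastereomers. Racemic 7 is esterified with (S)-2-methoxy-2-phenylacetic acid (DCC, DMAP, CH2Cl2) to the (S)-2-methoxy-2-phenylacetate of the (1R,2S,3S,4R) alcohol F5 and the (S)-2-methoxy-2-phenylacetate of the (1S,2R,3R,4S) alcohol F6. These are separated by chromatography or crystallisation, and F5 is eliminated under the acid conditions of step 5. This sets out from 7 and comes back at 9.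

**Step 5.** Acid may move the new double bond to the tetrasubstituted position between the aryl- and methyl-bearing carbons, which would destroy both stereocentres, or cause cationic dimerisation of the electron-rich styrene if contact with acid is prolonged. Fallback: a non-acidic syn elimination. Acetate 8 is cleaved (K2CO3, MeOH) to (1R,2S,3S,4R)-4-(3,4-dimethoxyphenyl)-6,7-dimethoxy-2,3-dimethyl-1,2,3,4-tetrahydronaphthalen-1-ol F7, which is dehydrated by the Burgess dehydration (methyl N-(triethylammoniosulfonyl)carbamate, toluene, 50 °C). The carbinol oxygen and the hydrogen on the adjacent carbon are cis, as the syn pathway requires. This sets out from 8 and comes back at 9.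

**Step 2.** Hydrogenolysis of a benzylic C–O bond on the metal surface may compete with the slow saturation of a tetrasubstituted alkene. Fallback: hydrogen-atom-transfer hydrogenation in solution, which goes through a tertiary carbon radical and does not insert into benzylic C–O bonds (Mn(dpm)3 cat., PhSiH3, t-BuOOH, i-PrOH, 25 °C). Both hydrogen atoms should again arrive from the open exo face. This sets out from 4 and comes back at 5 and makes no new compound.

## Further compounds

F1 | step 1 | 1,2-dibromo-4,5-dimethoxybenzene | COc1cc(Br)c(Br)cc1OC
F2 | step 1 | (2-bromo-4,5-dimethoxyphenyl)lithium | [Li]c1cc(OC)c(OC)cc1Br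
F3 | step 3 | racemic 4-bromo-6,7-dimethoxy-2,3-dimethyl-1,2,3,4-tetrahydronaphthalen-1-yl acetate (acetoxy trans to the cis methyl pair; both bromide epimers) | BrC1c2cc(OC)c(OC)cc2[C@H](OC(C)=O)[C@@H](C)[C@H]1C.BrC1c2cc(OC)c(OC)cc2[C@@H](OC(C)=O)[C@H](C)[C@@H]1C
F4 | step 3 | rac-(1R,2S,3S,4R)-4-(3,4-dimethoxyphenyl)-6,7-dimethoxy-2,3-dimethyl-1,2,3,4-tetrahydronaphthalen-1-yl acetate (racemate) | COc1ccc([C@@H]2c3cc(OC)c(OC)cc3[C@H](OC(C)=O)[C@@H](C)[C@H]2C)cc1OC.COc1ccc([C@H]2c3cc(OC)c(OC)cc3[C@@H](OC(C)=O)[C@H](C)[C@@H]2C)cc1OC
F5 | step 4 | (1R,2S,3S,4R)-4-(3,4-dimethoxyphenyl)-6,7-dimethoxy-2,3-dimethyl-1,2,3,4-tetrahydronaphthalen-1-yl (S)-2-methoxy-2-phenylacetate | COc1ccc([C@@H]2c3cc(OC)c(OC)cc3[C@H](OC(=O)[C@@H](OC)c3ccccc3)[C@@H](C)[C@H]2C)cc1OC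
F6 | step 4 | (1S,2R,3R,4S)-4-(3,4-dimethoxyphenyl)-6,7-dimethoxy-2,3-dimethyl-1,2,3,4-tetrahydronaphthalen-1-yl (S)-2-methoxy-2-phenylacetate | COc1ccc([C@H]2c3cc(OC)c(OC)cc3[C@@H](OC(=O)[C@@H](OC)c3ccccc3)[C@H](C)[C@@H]2C)cc1OC
F7 | step 5 | (1R,2S,3S,4R)-4-(3,4-dimethoxyphenyl)-6,7-dimethoxy-2,3-dimethyl-1,2,3,4-tetrahydronaphthalen-1-ol | COc1ccc([C@@H]2c3cc(OC)c(OC)cc3[C@H](O)[C@@H](C)[C@H]2C)cc1OC
F0 | step 2 | none | none
A1 | alternative 1 | 2-(3,4-dimethoxybenzyl)-4,5-dimethoxybenzaldehyde | COc1ccc(Cc2cc(OC)c(OC)cc2C=O)cc1OC
A2 | alternative 1 | 4-benzyl-3-[(E)-but-2-enoyl]oxazolidin-2-one (auxiliary stereochemistry not shown here or in A3) | C/C=C/C(=O)N1C(Cc2ccccc2)COC1=O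
A3 | alternative 1 | 1-aryl-4-hydroxy-2-methyltetralin-3-carbonyl oxazolidinone (1,2-trans, 2,3-trans, 3,4-cis) | COc1ccc([C@@H]2c3cc(OC)c(OC)cc3[C@H](O)[C@H](C(=O)N3C(Cc4ccccc4)COC3=O)[C@H]2C)cc1OC
A4 | alternative 2 | (R)-4-tert-butyl-2-(6,7-dimethoxy-3-methylnaphthalen-2-yl)-4,5-dihydrooxazole | COc1cc2cc(C)c(C3=N[C@H](C(C)(C)C)CO3)cc2cc1OC
A5 | alternative 2 | 3,4-dimethoxyphenyllithium | [Li]c1ccc(OC)c(OC)c1
A6 | alternative 2 | iodomethane | CI
A7 | alternative 2 | trans-1-aryl-2-methyl-2-oxazolinyl-1,2-dihydronaphthalene (aryl and new methyl trans) | COc1ccc([C@@H]2c3cc(OC)c(OC)cc3C=C(C)[C@]2(C)C2=N[C@H](C(C)(C)C)CO2)cc1OC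
A8 | alternative 3 | (Z)-3-(3,4-dimethoxyphenyl)-4,5-dimethyloct-5-ene-1,7-diyne with the C1 and C2 configurations of the target | C#C[C@@H](c1ccc(OC)c(OC)c1)[C@H](C)/C(C)=C\C#C
A9 | alternative 3 | bis(pinacolatoboryl)ethyne | CC1(C)OB(C#CB2OC(C)(C)C(C)(C)O2)OC1(C)C
A10 | alternative 3 | 6,7-bis(pinacolatoboryl) analogue of the target | COc1ccc([C@@H]2c3cc(B4OC(C)(C)C(C)(C)O4)c(B4OC(C)(C)C(C)(C)O4)cc3C=C(C)[C@H]2C)cc1OC
A11 | alternative 3 | CpCo(CO)2 | [Co+].[C-]#[O+].[C-]#[O+].c1cc[cH-]c1
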